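## Retrosynthetic overview

1. Glaucolide K (germacrane numbering: C1 CHOAc, C4/C5 oxirane, C6 lactone CH–O, C7=C11, C8 CH–O‑methacryloyl, C10 CHMe, C12 C=O, C13 CH2OAc) ⇒ its 4E‑alkene; epoxidation from the outer face and O8 methacryloylation come last.
2. Butenolide (second ring) ⇒ ring‑closing metathesis of a C6‑O 2‑(acetoxymethyl)acrylate (fragment C) onto a C7 exo‑methylene.
3. Ten‑membered carbocycle (first ring) ⇒ Nozaki–Hiyama–Kishi closure of C7–C8 (2‑bromoalkene onto aldehyde).
4. Open chain ⇒ late Negishi sp3–sp2 coupling at C3–C4 of alkyl iodide fragment A (C1–C3, C8–C10; C1/C10 by Brown crotylboration) with bis(vinyl halide) fragment B (C4–C7; C6 by CBS reduction).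
5. Ring order: carbocycle → butenolide → oxirane.

Assumption: the chromium‑mediated ring closure (step 19) is taken to give mainly the 8S alcohol (O8 syn to O6); any 8R epimer is separated by chromatography.

## Fragment A

Step 1
Reactants: 1 propane-1,3-diol
Product: 2 3-[(4-methoxybenzyl)oxy]propan-1-ol
Conditions: NaH (1 equiv), PMBCl (1 equiv), Bu4NI (cat.), 1 in excess (3 equiv), THF, 0 °C → rt
Reagents that add atoms: 4-methoxybenzyl chloride, COc1ccc(CCl)cc1
Why: Williamson etherification of the mono-alkoxide, with excess diol suppressing bis-alkylation.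

Step 2
Reactants: 2 3-[(4-methoxybenzyl)oxy]propan-1-ol
Product: 3 3-[(4-methoxybenzyl)oxy]propanal
Conditions: TEMPO (10 mol %), PhI(OAc)2 (1.1 equiv), CH2Cl2, rt
Reagents that add atoms: none
Why: TEMPO (oxoammonium) oxidation stops at the aldehyde and is neutral, so the β-alkoxy aldehyde does not eliminate.

Step 3
Reactants: 3 3-[(4-methoxybenzyl)oxy]propanal; 4 (Z)-but-2-ene
Product: 8 (3S,4S)-1-[(4-methoxybenzyl)oxy]-4-methylhex-5-en-3-ol, via (Z)-crotylpotassium 5 (not isolated), via (Z)-crotyldiisopinocampheylborane 6 (not isolated), via borinate ester 7 (not isolated)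
Conditions: 4, KOt-Bu, n-BuLi, THF, −78 → −45 °C; (+)-Ipc2BOMe [from (−)-α-pinene], −78 °C; BF3·OEt2; 3, −78 °C; then NaOH, H2O2, 0 °C → rt
Reagents that add atoms: none
Why: Brown asymmetric crotylboration, in which the Z-crotylborane adds through a chair Zimmerman–Traxler transition state (syn product) and the (−)-α-pinene-derived ligands steer it to the Re face of the aldehyde, setting 3S (C1) and 4S (C10).

Step 4
Reactants: 8 (3S,4S)-1-[(4-methoxybenzyl)oxy]-4-methylhex-5-en-3-ol
Product: 9 (3S,4S)-1-[(4-methoxybenzyl)oxy]-4-methylhex-5-en-3-yl acetate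
Conditions: Ac2O, pyridine, DMAP (cat.), CH2Cl2, 0 °C → rt
Reagents that add atoms: acetic anhydride, CC(=O)OC(C)=O
Why: DMAP-catalysed acylation installs the C1 acetate of the target early without touching a stereocentre.

Step 5
Reactants: 9 (3S,4S)-1-[(4-methoxybenzyl)oxy]-4-methylhex-5-en-3-yl acetate
Product: 10 (3S,4S)-1-hydroxy-4-methylhex-5-en-3-yl acetate
Conditions: DDQ (1.3 equiv), CH2Cl2/pH 7 buffer, 0 °C
Reagents that add atoms: none
Why: Oxidative PMB ether cleavage (benzylic hydride abstraction by DDQ, then hydrolysis) is neutral, so the acetate neither cleaves nor migrates.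

Step 6
Reactants: 10 (3S,4S)-1-hydroxy-4-methylhex-5-en-3-yl acetate
Product: 11 (3S,4S)-1-iodo-4-methylhex-5-en-3-yl acetate (fragment A)
Conditions: I2, PPh3, imidazole, CH2Cl2, 0 °C → rt
Reagents that add atoms: iodine, II
Why: Appel-type (Garegg–Samuelsson) iodination converts the primary alcohol into the iodide by SN2 displacement of the oxyphosphonium group.

## Fragment B

Step 7
Reactants: 12 prop-2-enal (acrolein)
Product: 14 2-bromoprop-2-enal, via 2,3-dibromopropanal 13 (not isolated)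
Conditions: Br2, CH2Cl2, −78 °C; then Et3N, −78 → 0 °C
Reagents that add atoms: bromine, BrBr
Why: Bromine addition to the alkene followed by E1cB loss of HBr from the acidic α-position gives the α-bromo enal.

Step 8
Reactants: 14 2-bromoprop-2-enal; 15 prop-1-yn-1-ylmagnesium bromide
Product: 16 rac-2-bromohex-1-en-4-yn-3-ol
Conditions: THF, −78 °C; aq NH4Cl
Reagents that add atoms: none
Why: Alkynyl Grignard reagents add 1,2 to enals, giving the racemic carbinol that carries C4–C7 and C15 of the target.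

Step 9
Reactants: 16 rac-2-bromohex-1-en-4-yn-3-ol
Product: 17 2-bromohex-1-en-4-yn-3-one
Conditions: MnO2 (15 equiv), CH2Cl2, 0 °C → rt, used at once
Reagents that add atoms: none
Why: MnO2 selectively oxidises the doubly activated (allylic and propargylic) alcohol to the ketone.

Step 10
Reactants: 17 2-bromohex-1-en-4-yn-3-one
Product: 18 (3R)-2-bromohex-1-en-4-yn-3-ol
Conditions: (S)-2-methyl-CBS-oxazaborolidine (0.2 equiv), catecholborane (1.5 equiv), toluene/CH2Cl2, −78 °C
Reagents that add atoms: none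
Why: Corey–Bakshi–Shibata reduction, in which the 1-bromovinyl group acts as the large and the linear propynyl group as the small substituent, so the (S)-catalyst delivers hydride to give the 3R alcohol (C6 of the target).

Step 11
Reactants: 18 (3R)-2-bromohex-1-en-4-yn-3-ol
Product: 19 (3R)-2-bromo-3-[(triethylsilyl)oxy]hex-1-en-4-yne
Conditions: TESCl, imidazole, CH2Cl2, 0 °C
Reagents that add atoms: chlorotriethylsilane, CC[Si](Cl)(CC)CC
Why: Imidazole-promoted silylation protects O6 as a TES ether that can later be removed in the presence of a TBS ether.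

Step 12
Reactants: 19 (3R)-2-bromo-3-[(triethylsilyl)oxy]hex-1-en-4-yne
Product: 21 (3R,4E)-2-bromo-5-iodo-3-[(triethylsilyl)oxy]hexa-1,4-diene (fragment B), via alkenylzirconocene chloride 20 (not isolated)
Conditions: Cp2Zr(H)Cl (1.4 equiv), THF, 23 → 45 °C; then I2, 0 °C
Reagents that add atoms: iodine, II
Why: Hydrozirconation–iodination, in which syn addition of Zr–H places zirconium on the less hindered methyl-bearing alkyne carbon and iodinolysis with retention gives the 4E iodide, while the electron-poor 1,1-disubstituted bromoalkene reacts more slowly.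

## Fragment C

Step 13
Reactants: 22 methyl 2-(hydroxymethyl)prop-2-enoate
Product: 23 2-(hydroxymethyl)prop-2-enoic acid
Conditions: LiOH·H2O, THF/H2O, 0 °C; then 1 M HCl to pH 2
Reagents that add atoms: lithium hydroxide, [Li+].[OH-]
Why: Saponification of the methyl ester (acyl substitution by hydroxide) under conditions too mild for conjugate addition.

Step 14
Reactants: 23 2-(hydroxymethyl)prop-2-enoic acid
Product: 24 2-(acetoxymethyl)prop-2-enoic acid
Conditions: AcCl (1.2 equiv), CH2Cl2, 0 °C → rt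
Reagents that add atoms: acetyl chloride, CC(Cl)=O
Why: O-Acetylation of the primary alcohol by acetyl chloride provides the C13 acetate of the target.

Step 15
Reactants: 24 2-(acetoxymethyl)prop-2-enoic acid
Product: 25 2-(acetoxymethyl)prop-2-enoyl chloride (fragment C)
Conditions: (COCl)2, DMF (cat.), CH2Cl2, 0 °C → rt, used crude
Reagents that add atoms: oxalyl chloride, O=C(Cl)C(Cl)=O
Why: Acid chloride formation by the Vilsmeier-type oxalyl chloride/DMF method proceeds under neutral conditions that leave the allylic acetate intact.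

## Fragment union, ring closures and end game

Step 16
Reactants: 11 (3S,4S)-1-iodo-4-methylhex-5-en-3-yl acetate; 21 (3R,4E)-2-bromo-5-iodo-3-[(triethylsilyl)oxy]hexa-1,4-diene
Product: 27 (3R,4E,8S,9S)-2-bromo-5,9-dimethyl-3-[(triethylsilyl)oxy]undeca-1,4,10-trien-8-yl acetate, via alkylzinc iodide 26 (not isolated)
Conditions: 11, Zn dust (activated with BrCH2CH2Br, TMSCl), THF/DMA, 40 °C; then 21, Pd(PPh3)4 (5 mol %), rt
Reagents that add atoms: none
Why: Negishi coupling, in which zinc inserts into the primary C–I bond and zerovalent palladium adds oxidatively to the alkenyl C–I bond far faster than to the C–Br bond, joining C3 to C4 with retention of the E geometry.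

Step 17
Reactants: 27 (3R,4E,8S,9S)-2-bromo-5,9-dimethyl-3-[(triethylsilyl)oxy]undeca-1,4,10-trien-8-yl acetate
Product: 29 (3S,4S,7E,9R)-10-bromo-1-hydroxy-3,7-dimethyl-9-[(triethylsilyl)oxy]undeca-7,10-dien-4-yl acetate, via B-alkyl-9-BBN adduct 28 (not isolated)
Conditions: 9-BBN (1.3 equiv), THF, 0 °C → rt; then NaBO3·4H2O, H2O, rt
Reagents that add atoms: sodium perborate, [Na+].[Na+].O[B-]1(O)OO[B-](O)(O)OO1
Why: Hydroboration–oxidation, in which 9-BBN adds anti-Markovnikov to the only monosubstituted alkene (the trisubstituted alkene and the bromoalkene are much slower) and perborate oxidises the C–B bond without harming acetate or TES ether.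

Step 18
Reactants: 29 (3S,4S,7E,9R)-10-bromo-1-hydroxy-3,7-dimethyl-9-[(triethylsilyl)oxy]undeca-7,10-dien-4-yl acetate
Product: 30 (3S,4S,7E,9R)-10-bromo-3,7-dimethyl-1-oxo-9-[(triethylsilyl)oxy]undeca-7,10-dien-4-yl acetate
Conditions: TEMPO (10 mol %), PhI(OAc)2 (1.1 equiv), CH2Cl2, rt
Reagents that add atoms: none
Why: TEMPO oxidation of the primary alcohol gives the C8 aldehyde without over-oxidation or epimerisation (the α-carbon is a CH2).

Step 19
Reactants: 30 (3S,4S,7E,9R)-10-bromo-3,7-dimethyl-1-oxo-9-[(triethylsilyl)oxy]undeca-7,10-dien-4-yl acetate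
Product: 31 (1S,4E,6R,8S,10S)-8-hydroxy-4,10-dimethyl-7-methylidene-6-[(triethylsilyl)oxy]cyclodec-4-en-1-yl acetate
Conditions: CrCl2 (8 equiv), NiCl2 (0.1 equiv), DMSO/THF, rt, 0.003 M (syringe pump)
Reagents that add atoms: none
Why: Nozaki–Hiyama–Kishi reaction, in which nickel-catalysed formation of the alkenylchromium from the C–Br bond and its chemoselective addition to the aldehyde at high dilution close the ten-membered ring, the C8 carbinol being set by the macrocyclic transition state (8S assumed).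

Step 20
Reactants: 31 (1S,4E,6R,8S,10S)-8-hydroxy-4,10-dimethyl-7-methylidene-6-[(triethylsilyl)oxy]cyclodec-4-en-1-yl acetate
Product: 32 (1S,4E,6R,8S,10S)-8-[(tert-butyldimethylsilyl)oxy]-4,10-dimethyl-7-methylidene-6-[(triethylsilyl)oxy]cyclodec-4-en-1-yl acetate
Conditions: TBSOTf, 2,6-lutidine, CH2Cl2, −78 → 0 °C
Reagents that add atoms: tert-butyldimethylsilyl triflate, CC(C)(C)[Si](C)(C)OS(=O)(=O)C(F)(F)F
Why: Silyl triflate silylation of the hindered secondary alcohol masks O8 during the acylation and metathesis at O6/C7.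

Step 21
Reactants: 32 (1S,4E,6R,8S,10S)-8-[(tert-butyldimethylsilyl)oxy]-4,10-dimethyl-7-methylidene-6-[(triethylsilyl)oxy]cyclodec-4-en-1-yl acetate
Product: 33 (1S,4E,6R,8S,10S)-8-[(tert-butyldimethylsilyl)oxy]-6-hydroxy-4,10-dimethyl-7-methylidenecyclodec-4-en-1-yl acetate
Conditions: HF·pyridine, pyridine, THF, 0 °C
Reagents that add atoms: none
Why: A triethylsilyl ether is cleaved far faster than a tert-butyldimethylsilyl ether by buffered HF, which frees only O6.

Step 22
Reactants: 33 (1S,4E,6R,8S,10S)-8-[(tert-butyldimethylsilyl)oxy]-6-hydroxy-4,10-dimethyl-7-methylidenecyclodec-4-en-1-yl acetate; 25 2-(acetoxymethyl)prop-2-enoyl chloride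
Product: 34 (1S,4E,6R,8S,10S)-6-{[2-(acetoxymethyl)prop-2-enoyl]oxy}-8-[(tert-butyldimethylsilyl)oxy]-4,10-dimethyl-7-methylidenecyclodec-4-en-1-yl acetate
Conditions: 25 (2 equiv), pyridine, CH2Cl2, 0 °C → rt
Reagents that add atoms: none
Why: Acylation of the secondary alcohol by the acid chloride uses pyridine only, without a nucleophilic catalyst, so the allylic acetate is not displaced in an SN2′ sense.

Step 23
Reactants: 34 (1S,4E,6R,8S,10S)-6-{[2-(acetoxymethyl)prop-2-enoyl]oxy}-8-[(tert-butyldimethylsilyl)oxy]-4,10-dimethyl-7-methylidenecyclodec-4-en-1-yl acetate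
Product: 35 (1S,4E,6R,8S,10S)-1,13-diacetoxy-8-[(tert-butyldimethylsilyl)oxy]germacra-4,7(11)-dien-12,6-olide
Conditions: second-generation Hoveyda–Grubbs catalyst RuCl2(SIMes)(=CH-C6H4-2-O-i-Pr) (2 × 10 mol %), toluene (5 mM), 90 °C, argon sparge
Reagents that add atoms: none
Why: Ring-closing metathesis of the two 1,1-disubstituted alkenes forms the tetrasubstituted C7=C11 bond of the butenolide, driven by five-membered ring formation and loss of ethene, with no stereocentre affected.

Step 24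
Reactants: 35 (1S,4E,6R,8S,10S)-1,13-diacetoxy-8-[(tert-butyldimethylsilyl)oxy]germacra-4,7(11)-dien-12,6-olide
Product: 36 (1S,4E,6R,8S,10S)-1,13-diacetoxy-8-hydroxygermacra-4,7(11)-dien-12,6-olide
Conditions: HF·pyridine, THF, 0 °C → rt; acylated at once
Reagents that add atoms: none
Why: Fluoride-driven Si–O cleavage frees O8 while the esters, the butenolide and the trisubstituted alkene are inert to HF·pyridine.

Step 25
Reactants: 36 (1S,4E,6R,8S,10S)-1,13-diacetoxy-8-hydroxygermacra-4,7(11)-dien-12,6-olide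
Product: 37 (1S,4E,6R,8S,10S)-1,13-diacetoxy-8-(methacryloyloxy)germacra-4,7(11)-dien-12,6-olide
Conditions: methacryloyl chloride, Et3N, DMAP (0.1 equiv), CH2Cl2, −20 → 0 °C
Reagents that add atoms: methacryloyl chloride, C=C(C)C(Cl)=O
Why: DMAP-catalysed acylation installs the methacrylate only after the metathesis, so that it cannot compete in the ring closure.

Step 26
Reactants: 37 (1S,4E,6R,8S,10S)-1,13-diacetoxy-8-(methacryloyloxy)germacra-4,7(11)-dien-12,6-olide
Product: 38 glaucolide K, (1S,4R,5R,6S,8S,10S)-1,13-diacetoxy-4,5-epoxy-8-(methacryloyloxy)germacr-7(11)-en-12,6-olide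
Conditions: m-CPBA (1.2 equiv), NaHCO3, CH2Cl2, 0 °C
Reagents that add atoms: 3-chloroperoxybenzoic acid, OOC(=O)c1cccc(Cl)c1
Why: Prilezhaev epoxidation of the only electron-rich alkene, where the E-olefin of the ten-membered ring exposes just its outer face (syn to the C6–O bond when H6 eclipses the C4 methyl), so syn oxygen transfer gives the 4R,5R trans-oxirane as in parthenolide-type germacranolides.

## Compound list

1 | propane-1,3-diol | OCCCO | starting material
2 | 3-[(4-methoxybenzyl)oxy]propan-1-ol | COc1ccc(COCCCO)cc1 | intermediate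
3 | 3-[(4-methoxybenzyl)oxy]propanal | COc1ccc(COCCC=O)cc1 | intermediate
4 | (Z)-but-2-ene | C/C=C\C | starting material
5 | (Z)-but-2-en-1-ylpotassium | C/C=C\C[K] | intermediate (not isolated)
6 | (Z)-crotyldiisopinocampheylborane, Ipc from (−)-α-pinene | C/C=C\CB([C@H]1C[C@H]2C[C@@H]([C@@H]1C)C2(C)C)[C@H]1C[C@H]2C[C@@H]([C@@H]1C)C2(C)C | intermediate (not isolated)
7 | diisopinocampheylborinate of alcohol 8 | C=C[C@H](C)[C@@H](OB([C@H]1C[C@H]2C[C@@H]([C@@H]1C)C2(C)C)[C@H]1C[C@H]2C[C@@H]([C@@H]1C)C2(C)C)CCOCc1ccc(OC)cc1 | intermediate (not isolated)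
8 | (3S,4S)-1-[(4-methoxybenzyl)oxy]-4-methylhex-5-en-3-ol | C=C[C@H](C)[C@@H](O)CCOCc1ccc(OC)cc1 | intermediate
9 | (3S,4S)-1-[(4-methoxybenzyl)oxy]-4-methylhex-5-en-3-yl acetate | C=C[C@H](C)[C@@H](OC(C)=O)CCOCc1ccc(OC)cc1 | intermediate
10 | (3S,4S)-1-hydroxy-4-methylhex-5-en-3-yl acetate | C=C[C@H](C)[C@@H](OC(C)=O)CCO | intermediate
11 | (3S,4S)-1-iodo-4-methylhex-5-en-3-yl acetate (fragment A) | C=C[C@H](C)[C@@H](OC(C)=O)CCI | intermediate
12 | prop-2-enal (acrolein) | C=CC=O | starting material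
13 | 2,3-dibromopropanal | O=CC(Br)CBr | intermediate (not isolated)
14 | 2-bromoprop-2-enal | C=C(Br)C=O | intermediate
15 | prop-1-yn-1-ylmagnesium bromide | CC#C[Mg]Br | starting material
16 | rac-2-bromohex-1-en-4-yn-3-ol | CC#CC(O)C(Br)=C | intermediate
17 | 2-bromohex-1-en-4-yn-3-one | CC#CC(=O)C(Br)=C | intermediate
18 | (3R)-2-bromohex-1-en-4-yn-3-ol | CC#C[C@H](C(Br)=C)O | intermediate
19 | (3R)-2-bromo-3-[(triethylsilyl)oxy]hex-1-en-4-yne | CC#C[C@H](C(Br)=C)O[Si](CC)(CC)CC | intermediate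
20 | chloro{(2E,4R)-5-bromo-4-[(triethylsilyl)oxy]hexa-2,5-dien-2-yl}zirconocene | C/C(=C\[C@H](C(Br)=C)O[Si](CC)(CC)CC)[Zr](Cl)(C1C=CC=C1)C1C=CC=C1 | intermediate (not isolated)
21 | (3R,4E)-2-bromo-5-iodo-3-[(triethylsilyl)oxy]hexa-1,4-diene (fragment B) | I/C(C)=C/[C@H](C(Br)=C)O[Si](CC)(CC)CC | intermediate
22 | methyl 2-(hydroxymethyl)prop-2-enoate | C=C(CO)C(=O)OC | starting material
23 | 2-(hydroxymethyl)prop-2-enoic acid | C=C(CO)C(=O)O | intermediate
24 | 2-(acetoxymethyl)prop-2-enoic acid | C=C(COC(C)=O)C(=O)O | intermediate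
25 | 2-(acetoxymethyl)prop-2-enoyl chloride (fragment C) | C=C(COC(C)=O)C(Cl)=O | intermediate
26 | [(3S,4S)-3-acetoxy-4-methylhex-5-en-1-yl]zinc iodide | C=C[C@H](C)[C@@H](OC(C)=O)CC[Zn]I | intermediate (not isolated)
27 | (3R,4E,8S,9S)-2-bromo-5,9-dimethyl-3-[(triethylsilyl)oxy]undeca-1,4,10-trien-8-yl acetate | C=C[C@H](C)[C@@H](OC(C)=O)CC/C(C)=C/[C@H](C(Br)=C)O[Si](CC)(CC)CC | intermediate
28 | 9-[(3S,4S,7E,9R)-4-acetoxy-10-bromo-3,7-dimethyl-9-[(triethylsilyl)oxy]undeca-7,10-dien-1-yl]-9-borabicyclo[3.3.1]nonane | B1(CC[C@H](C)[C@@H](OC(C)=O)CC/C(C)=C/[C@H](C(Br)=C)O[Si](CC)(CC)CC)C2CCCC1CCC2 | intermediate (not isolated)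
29 | (3S,4S,7E,9R)-10-bromo-1-hydroxy-3,7-dimethyl-9-[(triethylsilyl)oxy]undeca-7,10-dien-4-yl acetate | OCC[C@H](C)[C@@H](OC(C)=O)CC/C(C)=C/[C@H](C(Br)=C)O[Si](CC)(CC)CC | intermediate
30 | (3S,4S,7E,9R)-10-bromo-3,7-dimethyl-1-oxo-9-[(triethylsilyl)oxy]undeca-7,10-dien-4-yl acetate | O=CC[C@H](C)[C@@H](OC(C)=O)CC/C(C)=C/[C@H](C(Br)=C)O[Si](CC)(CC)CC | intermediate
31 | (1S,4E,6R,8S,10S)-8-hydroxy-4,10-dimethyl-7-methylidene-6-[(triethylsilyl)oxy]cyclodec-4-en-1-yl acetate | O[C@H]1C[C@H](C)[C@@H](OC(C)=O)CC/C(C)=C/[C@@H](O[Si](CC)(CC)CC)C1=C | intermediate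
32 | (1S,4E,6R,8S,10S)-8-[(tert-butyldimethylsilyl)oxy]-4,10-dimethyl-7-methylidene-6-[(triethylsilyl)oxy]cyclodec-4-en-1-yl acetate | CC(C)(C)[Si](C)(C)O[C@H]1C[C@H](C)[C@@H](OC(C)=O)CC/C(C)=C/[C@@H](O[Si](CC)(CC)CC)C1=C | intermediate
33 | (1S,4E,6R,8S,10S)-8-[(tert-butyldimethylsilyl)oxy]-6-hydroxy-4,10-dimethyl-7-methylidenecyclodec-4-en-1-yl acetate | CC(C)(C)[Si](C)(C)O[C@H]1C[C@H](C)[C@@H](OC(C)=O)CC/C(C)=C/[C@@H](O)C1=C | intermediate
34 | (1S,4E,6R,8S,10S)-6-{[2-(acetoxymethyl)prop-2-enoyl]oxy}-8-[(tert-butyldimethylsilyl)oxy]-4,10-dimethyl-7-methylidenecyclodec-4-en-1-yl acetate | CC(C)(C)[Si](C)(C)O[C@H]1C[C@H](C)[C@@H](OC(C)=O)CC/C(C)=C/[C@@H](OC(=O)C(=C)COC(C)=O)C1=C | intermediate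
35 | (1S,4E,6R,8S,10S)-1,13-diacetoxy-8-[(tert-butyldimethylsilyl)oxy]germacra-4,7(11)-dien-12,6-olide | CC(C)(C)[Si](C)(C)O[C@H]1C[C@H](C)[C@@H](OC(C)=O)CC/C(C)=C/[C@H]2OC(=O)C(COC(C)=O)=C12 | intermediate
36 | (1S,4E,6R,8S,10S)-1,13-diacetoxy-8-hydroxygermacra-4,7(11)-dien-12,6-olide | O[C@H]1C[C@H](C)[C@@H](OC(C)=O)CC/C(C)=C/[C@H]2OC(=O)C(COC(C)=O)=C12 | intermediate
37 | (1S,4E,6R,8S,10S)-1,13-diacetoxy-8-(methacryloyloxy)germacra-4,7(11)-dien-12,6-olide | C=C(C)C(=O)O[C@H]1C[C@H](C)[C@@H](OC(C)=O)CC/C(C)=C/[C@H]2OC(=O)C(COC(C)=O)=C12 | intermediate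
38 | glaucolide K, (1S,4R,5R,6S,8S,10S)-1,13-diacetoxy-4,5-epoxy-8-(methacryloyloxy)germacr-7(11)-en-12,6-olide | C=C(C)C(=O)O[C@H]1C[C@H](C)[C@@H](OC(C)=O)CC[C@@]2(C)O[C@@H]2[C@H]2OC(=O)C(COC(C)=O)=C12 | target

## Step count and risks

Total step count: 26. Longest linear sequence: 17 steps (1–6, then 16–26; the branch 7–12, then 16–26 is equally long).

Steps most likely to fail:

Step 10 (CBS reduction of 17). The cross-conjugated bromo-enynone 17 is a sensitive Michael acceptor, and the facial discrimination between a 1-bromovinyl and a propynyl group is not established. Fallback, setting out from racemic 16 and coming back at 18: leave out the oxidation and resolve 16 by lipase-catalysed transesterification (Amano lipase PS, vinyl acetate, t-BuOMe, rt, about 50 % conversion). By the Kazlauskas rule (bromovinyl large, propynyl medium) the R enantiomer is acylated to (3R)-2-bromohex-1-en-4-yn-3-yl acetate F1, which is separated from the unreacted S alcohol and methanolysed (K2CO3, MeOH, 0 °C) to 18.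

Step 19 (chromium-mediated ring closure). The yield of a ten-membered ring and, above all, the configuration at C8 are not under reagent control. Fallback, setting out from 31 (any C8 epimer ratio) and coming back at 31: oxidise with Dess–Martin periodinane to the α-methylene ketone (1S,4E,6R,10S)-4,10-dimethyl-7-methylidene-8-oxo-6-[(triethylsilyl)oxy]cyclodec-4-en-1-yl acetate F2, then reduce under reagent control with (R)-2-methyl-CBS-oxazaborolidine and catecholborane at −78 °C. With the α-branched alkenyl group as the large and the ring CH2 as the small substituent this gives the 8S alcohol 31, so that C8 is set by hydride delivery and not in the C–C bond formation.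

Step 23 (metathesis to a tetrasubstituted butenolide). Both alkenes are 1,1-disubstituted, one is electron-poor, and the site is flanked by two oxygenated stereocentres, so catalyst loading may fail. Fallback, setting out from 33 and coming back at 35 (relay metathesis):
- hex-5-enal and tert-butyl acrylate give, by Morita–Baylis–Hillman reaction (DABCO), tert-butyl 3-hydroxy-2-methylideneoct-7-enoate F3;
- acetylation (Ac2O, DMAP) and DABCO-mediated allylic transposition give tert-butyl (2E)-2-(acetoxymethyl)octa-2,7-dienoate F4;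
- CF3CO2H frees (2E)-2-(acetoxymethyl)octa-2,7-dienoic acid F5;
- Yamaguchi esterification of 33 (2,4,6-trichlorobenzoyl chloride, Et3N, then DMAP) gives the relay ester (1S,4E,6R,8S,10S)-6-{[(2E)-2-(acetoxymethyl)octa-2,7-dienoyl]oxy}-8-[(tert-butyldimethylsilyl)oxy]-4,10-dimethyl-7-methylidenecyclodec-4-en-1-yl acetate F6;
- the second-generation Hoveyda–Grubbs catalyst then loads on the unhindered terminal vinyl group, expels cyclopentene, and is thereby delivered as the ruthenium alkylidene onto C11, next to the exo-methylene, where it closes to 35.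

Further compounds
F1 | step 10 | (3R)-2-bromohex-1-en-4-yn-3-yl acetate | CC#C[C@H](C(Br)=C)OC(C)=O
F2 | step 19 | (1S,4E,6R,10S)-4,10-dimethyl-7-methylidene-8-oxo-6-[(triethylsilyl)oxy]cyclodec-4-en-1-yl acetate | O=C1C[C@H](C)[C@@H](OC(C)=O)CC/C(C)=C/[C@@H](O[Si](CC)(CC)CC)C1=C
F3 | step 23 | tert-butyl 3-hydroxy-2-methylideneoct-7-enoate | C=CCCCC(O)C(=C)C(=O)OC(C)(C)C
F4 | step 23 | tert-butyl (2E)-2-(acetoxymethyl)octa-2,7-dienoate | C=CCCC/C=C(\COC(C)=O)C(=O)OC(C)(C)C
F5 | step 23 | (2E)-2-(acetoxymethyl)octa-2,7-dienoic acid | C=CCCC/C=C(\COC(C)=O)C(=O)O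
F6 | step 23 | (1S,4E,6R,8S,10S)-6-{[(2E)-2-(acetoxymethyl)octa-2,7-dienoyl]oxy}-8-[(tert-butyldimethylsilyl)oxy]-4,10-dimethyl-7-methylidenecyclodec-4-en-1-yl acetate | CC(C)(C)[Si](C)(C)O[C@H]1C[C@H](C)[C@@H](OC(C)=O)CC/C(C)=C/[C@@H](OC(=O)C(/COC(C)=O)=C/CCCC=C)C1=C
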